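The earlier runs and the new flask come from a simulation on assumed constants.

| flask | D | X | remark | time | volume of the second phase over the first |
|---|---|---|---|---|---|
| theta | 0.54 M | 2 equiv | run made earlier |  |  |
| flask | 0.27 M | 2.00 equiv |  | 10 d | 1.0 |

theta run (percent of the D charged)

| time / h | Z / % |
|---|---|
| 4.00 | 0 |
| 12.0 | 1.3 |
| 20.0 | 4.6 |
| 30.0 | 6.1 |
| 50.0 | 10.7 |

(standard deviation of a reading: 0.5 percentage points)

- in the second phase: X; everything else is in the first
- charges count per volume of the first phase; a concentration in a rate is the amount of a species over the volume of its own phase; every rate counts per litre of the first phase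
- what was read earlier has a scatter of 0.5 percentage points, one standard deviation
- steps that have been proposed: D + E <-> Z; Z <-> G; E <-> X; E <-> J
- the earlier runs hold the two phases in the same ratio of volumes as the flask asked about

- Sunday's: doubling the amount of X, all else as stated
- Monday's: doubling the transfer coefficient of X, all else as stated

* how much Z there is at 10 d, in percent of the D charged
* the change that raises the amount of Z at 10 d, in percent of the D charged most ("none" if none brings more than 2 percentage points) (Sunday's / Monday's / none)
* amount of Z at 10 d, in percent of the D charged, after Monday's

- No constant is given, so you make one from the theta run: between 12.0 h and 50.0 h Z climbs from 1.3% to 10.7%, and that slope divided by the 0.54 M of D charged gives 0.00458 /M/h, the charge-specific rate: the fraction of the D charge turned into Z per hour, per molar of charge.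
- Take the main step first. You assume that E stays in proportion to X, so at equal equivalents w times the charge is a pseudo-first-order rate for D, and the flask at 0.27 M, held on that straight line for 10 d, reaches 29.7% of its charge.
- Now add what the step consumes: as a fraction of the charge turns into Z, D falls by that fraction and X, at 2.00 equiv, by half of it in terms of its own charge, so the rate sinks by the sum, and averaged over the run the line loses 22.3% of itself, which brings this flask to 23.1%, the number I commit to.
- You put no figure on the rest, G and J, so this number carries nothing for them, and you expect them to lower it.
- On the same assumption Sunday's doubles the line while Monday's leaves w alone, so I name Sunday's and keep 23.1% for Monday's.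
- The forecast gives 30%, Sunday's and 40%, on the ground that “one run cannot fix the regime”; its first figure stands higher than mine.

The flask holds 17.4% of Z at 10 d and 20.0% after Monday's, and Sunday's is the better change, gaining 10 percentage points against 2.6 points. Beside the Z stands 15.3% of G at 10.0 d. Put to use on this flask, w gives 2.97% at 1.00 d, where Z stands at 3.02%, but at 10 d the line's 29.7% stands higher than the flask.

    D + E ⇌ Z (K = 3.61 /M, k = 0.0929 /M/h)
    Z ⇌ G (K = 0.912, k = 0.0338 /h)
    E ⇌ X, rate k3*([E] - [X]/K3) per volume of the first phase (partition coefficient = 1.37, kL = 0.00622 /h)
    E ⇌ J (K = 2.82, k = 0.0147 /h)

For the neighbour charged with 0.68 M of D, w gives a line of 74.8% and the same correction brings it to 32.8%. The computed neighbour holds 27.2% of Z.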